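Ring A is a benzoate with oxygen on C3 and C5 and the ring B aroyl group on C2. It is therefore the carbocyclic isomer of a 6-methyl-2-pyranone that bears this aroyl group at C5 and the ester at C4. The route rests on the C4–C5 bond of ring A: methoxide opens the lactone and the former 6-methyl carbon closes onto the freed ester carbonyl. One operation thus converts the heterocycle into the aromatic 3,5-diol with ester and ketone in place. The pyranone comes from a ring B aroylacetone (made from orcinol bis-MOM ether) and dimethyl acetylenedicarboxylate. Differentiation of the two ring A phenols, MOM removal, monoacetylation of ring B and hydrogenolysis complete the target.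

Key step: step 5

Remark on the chemistry: adduct 8 of step 4 is the neutral C–H acid, and enolate 10 of step 5 is the methoxymagnesium salt of its conjugate base, formed directly from the lactone without passing through neutral 8. Both have the two ester groups trans (E by the sequence rules), the only geometry that puts the distal ester beside the diketone unit; the pyranone ring enforces it.

Step 1
Reactants: 1 orcinol (5-methylbenzene-1,3-diol)
Product: 2 1,3-bis(methoxymethoxy)-5-methylbenzene
Conditions: NaH, MOMCl, DMF, 0 °C to rt
Reagents that add atoms: chloromethyl methyl ether (MOMCl), COCCl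
Why: Double O-alkylation of the bis-phenoxide with the reactive alpha-chloro ether (Williamson-type acetal formation) should be clean because both phenols are unhindered and equivalent.

Step 2
Reactants: 2 1,3-bis(methoxymethoxy)-5-methylbenzene; 3 N-methoxy-N-methylacetamide
Product: 5 1-[2,6-bis(methoxymethoxy)-4-methylphenyl]ethan-1-one, via aryllithium 4 (not isolated)
Conditions: n-BuLi, THF, 0 °C; then 3, −78 °C to rt; H2O
Reagents that add atoms: none
Why: Directed ortho metalation places lithium at C2 between the two cooperating MOM ethers, and acylation with the N-methoxy-N-methylamide (Weinreb ketone synthesis) should stop at the ketone because the chelated tetrahedral adduct survives until the aqueous quench.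

Step 3
Reactants: 5 1-[2,6-bis(methoxymethoxy)-4-methylphenyl]ethan-1-one
Product: 6 1-[2,6-bis(methoxymethoxy)-4-methylphenyl]butane-1,3-dione
Conditions: NaH, EtOAc, THF, 65 °C; then AcOH
Reagents that add atoms: ethyl acetate, CCOC(C)=O
Why: In this crossed Claisen condensation the sodium enolate of the hindered methyl ketone is acylated by ethyl acetate, and formation of the stable diketonate salt drives the equilibrium.

Step 4
Reactants: 6 1-[2,6-bis(methoxymethoxy)-4-methylphenyl]butane-1,3-dione; 7 dimethyl acetylenedicarboxylate
Product: 9 methyl 5-[2,6-bis(methoxymethoxy)-4-methylbenzoyl]-6-methyl-2-oxo-2H-pyran-4-carboxylate, via open-chain butenedioate adduct 8 (not isolated)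
Conditions: K2CO3 (cat.), MeCN, 0 °C to 60 °C
Reagents that add atoms: none
Why: Base-catalysed Michael addition of the diketone central carbon to the acetylenic diester gives, by anti protonation, the E-configured adduct 8, whose less hindered acetyl enol oxygen lies beside the distal ester and lactonises with loss of methanol, a known pyranone synthesis from 1,3-diketones and acetylenedicarboxylates.

Step 5
Reactants: 9 methyl 5-[2,6-bis(methoxymethoxy)-4-methylbenzoyl]-6-methyl-2-oxo-2H-pyran-4-carboxylate
Product: 12 methyl 2-[2,6-bis(methoxymethoxy)-4-methylbenzoyl]-3,5-dihydroxybenzoate, via ring-opened magnesium enolate 10 (not isolated), via cyclohexenedione Claisen product 11 (not isolated)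
Conditions: Mg(OMe)2, MeOH, reflux; then cold 1 M HCl
Reagents that add atoms: none
Why: Methoxide from the magnesium alkoxide adds to the lactone carbonyl (pyranone C2) and opens the ring to the methoxymagnesium enolate 10, in which the new methyl ester stays beside the diketone unit because the ring had fixed the geometry of the C3=C4 double bond. Deprotonation of the acetyl methyl group, the only enolisable position because the ketone has no alpha hydrogen on its ring B side, gives a terminal carbanion that attacks this ester carbonyl in a Claisen (Dieckmann-type) condensation to form the C4–C5 bond of ring A, and loss of methoxide gives cyclohexenedione 11, which enolises at once to the aromatic 3,5-diol 12. The closest known reaction type is the alkoxide-induced isomerisation of 5-acyl-6-methyl-2-pyranones to acylresorcinols. Ring A closes in a 6-(enolendo)-exo-trig mode, which is stereoelectronically allowed, whereas attack on the ester at C1 would be a disfavoured 5-(enolendo)-exo-trig closure. No stereocentre remains in the product, since the only sp3 methine of 11 is lost on aromatisation. The step needs carbon–carbon closure to win over relactonisation, and this is secured because ring opening and relactonisation are reversible under methoxide while aromatisation of ring A is not.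

Step 6
Reactants: 12 methyl 2-[2,6-bis(methoxymethoxy)-4-methylbenzoyl]-3,5-dihydroxybenzoate
Product: 13 methyl 5-(benzyloxy)-2-[2,6-bis(methoxymethoxy)-4-methylbenzoyl]-3-hydroxybenzoate
Conditions: BnBr (1.05 equiv), K2CO3, acetone, rt
Reagents that add atoms: benzyl bromide, BrCc1ccccc1
Why: Williamson etherification should select the C5 phenol, which is para to the ketone and therefore the more acidic and unhindered one, whereas the C3 phenol is hydrogen-bonded to the ketone and flanked by it.

Step 7
Reactants: 13 methyl 5-(benzyloxy)-2-[2,6-bis(methoxymethoxy)-4-methylbenzoyl]-3-hydroxybenzoate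
Product: 14 methyl 5-(benzyloxy)-2-[2,6-bis(methoxymethoxy)-4-methylbenzoyl]-3-methoxybenzoate
Conditions: MeI, K2CO3, DMF, 40 °C
Reagents that add atoms: iodomethane, CI
Why: Williamson O-methylation of the remaining chelated phenol should proceed with excess iodomethane in a polar aprotic solvent, since no other free hydroxyl group is left.

Step 8
Reactants: 14 methyl 5-(benzyloxy)-2-[2,6-bis(methoxymethoxy)-4-methylbenzoyl]-3-methoxybenzoate
Product: 15 methyl 5-(benzyloxy)-2-(2,6-dihydroxy-4-methylbenzoyl)-3-methoxybenzoate
Conditions: HCl (cat.), MeOH/THF, 40 °C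
Reagents that add atoms: none
Why: Acid-catalysed acetal exchange with methanol removes both MOM ethers, while the benzyl ether and the methyl ether are inert and transesterification of the methyl ester is degenerate.

Step 9
Reactants: 15 methyl 5-(benzyloxy)-2-(2,6-dihydroxy-4-methylbenzoyl)-3-methoxybenzoate
Product: 16 methyl 2-(2-acetoxy-6-hydroxy-4-methylbenzoyl)-5-(benzyloxy)-3-methoxybenzoate
Conditions: Ac2O (1.05 equiv), pyridine, CH2Cl2, 0 °C
Reagents that add atoms: acetic anhydride, CC(=O)OC(C)=O
Why: O-Acylation of one of the two equivalent ring B phenols should stop at the monoacetate because the remaining phenol is then locked in a hydrogen bond to the ketone and is far less nucleophilic, the effect that makes mono-O-functionalisation of 2,6-dihydroxyaryl ketones selective.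

Step 10
Reactants: 16 methyl 2-(2-acetoxy-6-hydroxy-4-methylbenzoyl)-5-(benzyloxy)-3-methoxybenzoate
Product: 17 penibenzophenone C, methyl 2-(2-acetoxy-6-hydroxy-4-methylbenzoyl)-5-hydroxy-3-methoxybenzoate
Conditions: H2 (1 atm), Pd/C, EtOAc, rt
Reagents that add atoms: none
Why: Catalytic hydrogenolysis of the benzyl ether under neutral conditions in a non-nucleophilic solvent should leave the aryl acetate, the methyl ester and the hindered diaryl ketone intact.

Compound list
1 | orcinol (5-methylbenzene-1,3-diol) | Cc1cc(O)cc(O)c1 | starting material
2 | 1,3-bis(methoxymethoxy)-5-methylbenzene | COCOc1cc(C)cc(OCOC)c1 | intermediate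
3 | N-methoxy-N-methylacetamide | CON(C)C(C)=O | starting material
4 | [2,6-bis(methoxymethoxy)-4-methylphenyl]lithium (not isolated) | [Li]c1c(OCOC)cc(C)cc1OCOC | intermediate
5 | 1-[2,6-bis(methoxymethoxy)-4-methylphenyl]ethan-1-one | CC(=O)c1c(OCOC)cc(C)cc1OCOC | intermediate
6 | 1-[2,6-bis(methoxymethoxy)-4-methylphenyl]butane-1,3-dione | CC(=O)CC(=O)c1c(OCOC)cc(C)cc1OCOC | intermediate
7 | dimethyl acetylenedicarboxylate (dimethyl but-2-ynedioate) | COC(=O)C#CC(=O)OC | starting material
8 | dimethyl (E)-2-{1-[2,6-bis(methoxymethoxy)-4-methylphenyl]-1,3-dioxobutan-2-yl}but-2-enedioate (not isolated; the diketone carbon is racemic and enolisable) | COC(=O)/C=C(/C(=O)OC)C(C(C)=O)C(=O)c1c(OCOC)cc(C)cc1OCOC | intermediate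
9 | methyl 5-[2,6-bis(methoxymethoxy)-4-methylbenzoyl]-6-methyl-2-oxo-2H-pyran-4-carboxylate | COC(=O)C1=CC(=O)OC(C)=C1C(=O)c1c(OCOC)cc(C)cc1OCOC | intermediate
10 | methoxymagnesium enolate of dimethyl (E)-2-{1-[2,6-bis(methoxymethoxy)-4-methylphenyl]-1-oxo-3-oxidobut-2-en-2-yl}but-2-enedioate (not isolated; drawn with the charge on the former ring oxygen, one resonance form of the chelated diketonate) | COC(=O)/C=C(/C(=O)OC)C(C(=O)c1c(OCOC)cc(C)cc1OCOC)=C(C)[O-].[Mg+2].C[O-] | intermediate
11 | methyl 6-[2,6-bis(methoxymethoxy)-4-methylbenzoyl]-3,5-dioxocyclohex-1-ene-1-carboxylate (not isolated; keto tautomer of 12, racemic and enolisable at C6, present as its magnesium enolate) | COC(=O)C1=CC(=O)CC(=O)C1C(=O)c1c(OCOC)cc(C)cc1OCOC | intermediate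
12 | methyl 2-[2,6-bis(methoxymethoxy)-4-methylbenzoyl]-3,5-dihydroxybenzoate | COC(=O)c1cc(O)cc(O)c1C(=O)c1c(OCOC)cc(C)cc1OCOC | intermediate
13 | methyl 5-(benzyloxy)-2-[2,6-bis(methoxymethoxy)-4-methylbenzoyl]-3-hydroxybenzoate | COC(=O)c1cc(OCc2ccccc2)cc(O)c1C(=O)c1c(OCOC)cc(C)cc1OCOC | intermediate
14 | methyl 5-(benzyloxy)-2-[2,6-bis(methoxymethoxy)-4-methylbenzoyl]-3-methoxybenzoate | COC(=O)c1cc(OCc2ccccc2)cc(OC)c1C(=O)c1c(OCOC)cc(C)cc1OCOC | intermediate
15 | methyl 5-(benzyloxy)-2-(2,6-dihydroxy-4-methylbenzoyl)-3-methoxybenzoate | COC(=O)c1cc(OCc2ccccc2)cc(OC)c1C(=O)c1c(O)cc(C)cc1O | intermediate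
16 | methyl 2-(2-acetoxy-6-hydroxy-4-methylbenzoyl)-5-(benzyloxy)-3-methoxybenzoate | COC(=O)c1cc(OCc2ccccc2)cc(OC)c1C(=O)c1c(O)cc(C)cc1OC(C)=O | intermediate
17 | penibenzophenone C, methyl 2-(2-acetoxy-6-hydroxy-4-methylbenzoyl)-5-hydroxy-3-methoxybenzoate (no stereocentre) | COC(=O)c1cc(O)cc(OC)c1C(=O)c1c(O)cc(C)cc1OC(C)=O | target

Total step count: 10
Longest linear sequence: 10 steps (1 to 17)

Steps most likely to fail

Step 5 (key step). The methyl-ketone carbanion may form too slowly under alkoxide after the lactone opens. The chain could then relactonise, lose its acetyl group by retro-Claisen cleavage, or close onto the neighbouring ester. The fallback sets out from 2 and comes back at 14, and builds ring A by cycloaddition and aromatisation instead of recyclisation. Compound 2 is lithiated as in step 2 and quenched with DMF to give 2,6-bis(methoxymethoxy)-4-methylbenzaldehyde F1. Lithiated methyl propiolate (LiN(SiMe3)2, THF, −78 °C) adds to it to give racemic methyl 4-[2,6-bis(methoxymethoxy)-4-methylphenyl]-4-hydroxybut-2-ynoate F2. MnO2 in CH2Cl2 oxidises this to methyl 4-[2,6-bis(methoxymethoxy)-4-methylphenyl]-4-oxobut-2-ynoate F3. Diels–Alder reaction of F3 with 1,1-dimethoxy-3-(trimethylsilyloxy)buta-1,3-diene (toluene, rt to 60 °C) should give methyl 2-[2,6-bis(methoxymethoxy)-4-methylbenzoyl]-3,3-dimethoxy-5-(trimethylsilyloxy)cyclohexa-1,4-diene-1-carboxylate F4, not isolated. The nucleophilic CH2 terminus of the diene should bond to the alkyne carbon beta to the ketone, which sets the required orientation. F4 aromatises by loss of methanol and is desilylated on aqueous NH4Cl work-up to methyl 2-[2,6-bis(methoxymethoxy)-4-methylbenzoyl]-5-hydroxy-3-methoxybenzoate F5, which already carries the C3 methyl ether. Benzylation of its single phenol (BnBr, K2CO3, acetone) gives 14.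

Step 4. Addition through the enol oxygen, double addition, or base-induced oligomerisation of the acetylenic ester may outrun the C-addition, or the adduct may stall before lactonisation. Lactonisation through the aroyl oxygen would not be a failure, since the isomeric pyranone opens to the same enolate in step 5. The fallback sets out from 6 and 7 and comes back at 9, and replaces the catalytic addition to the alkyne by a stoichiometric addition–elimination. Compound 7 is hydrochlorinated (LiCl, AcOH, MeCN, 70 °C) to dimethyl (Z)-2-chlorobut-2-enedioate F6. The pre-formed sodium enolate of 6 (NaH, THF, 0 °C) displaces chloride from F6 by conjugate addition and elimination to give the open-chain adduct 8. Here 8 is isolated after acidification and lactonised in a separate operation to 9 by heating in toluene with catalytic Et3N.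

Step 9. Acetylation of the second ring B phenol may compete with the first, or conversion may stay incomplete, leaving a mixture of diol, monoacetate and diacetate. The fallback sets out from 15 and comes back at 16, and reaches the monoacetate by subtraction. Compound 15 is acetylated exhaustively (Ac2O, Et3N, DMAP (cat.), CH2Cl2) to methyl 5-(benzyloxy)-2-(2,6-diacetoxy-4-methylbenzoyl)-3-methoxybenzoate F7. One acetate is then removed by methanolysis with K2CO3 (1 equiv) in MeOH at 0 °C. The phenoxide that is released is conjugated and chelated to the ketone and makes the second aryl ester a much poorer leaving group, so the reaction should stop at 16.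

Further compounds
F1 | step 5 | 2,6-bis(methoxymethoxy)-4-methylbenzaldehyde | O=Cc1c(OCOC)cc(C)cc1OCOC
F2 | step 5 | methyl 4-[2,6-bis(methoxymethoxy)-4-methylphenyl]-4-hydroxybut-2-ynoate (racemic) | COC(=O)C#CC(O)c1c(OCOC)cc(C)cc1OCOC
F3 | step 5 | methyl 4-[2,6-bis(methoxymethoxy)-4-methylphenyl]-4-oxobut-2-ynoate | COC(=O)C#CC(=O)c1c(OCOC)cc(C)cc1OCOC
F4 | step 5 | methyl 2-[2,6-bis(methoxymethoxy)-4-methylbenzoyl]-3,3-dimethoxy-5-(trimethylsilyloxy)cyclohexa-1,4-diene-1-carboxylate | COC(=O)C1=C(C(=O)c2c(OCOC)cc(C)cc2OCOC)C(OC)(OC)C=C(O[Si](C)(C)C)C1
F5 | step 5 | methyl 2-[2,6-bis(methoxymethoxy)-4-methylbenzoyl]-5-hydroxy-3-methoxybenzoate | COC(=O)c1cc(O)cc(OC)c1C(=O)c1c(OCOC)cc(C)cc1OCOC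
F6 | step 4 | dimethyl (Z)-2-chlorobut-2-enedioate | COC(=O)/C=C(/C(=O)OC)Cl
F7 | step 9 | methyl 5-(benzyloxy)-2-(2,6-diacetoxy-4-methylbenzoyl)-3-methoxybenzoate | COC(=O)c1cc(OCc2ccccc2)cc(OC)c1C(=O)c1c(OC(C)=O)cc(C)cc1OC(C)=O
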